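Ring carbons are numbered C1–C15 in the order of the target SMILES: norbornane C1–C5, C10, C15 (bridgeheads C2 and C5; bridges C15, C3–C4 and C1–C10), ring B C5–C10, ring A C8, C9, C11–C14. Without C10 the norbornane is a bicyclo[2.1.1]hexane whose two one-carbon bridges (C1, C15) are what a crossed [2+2] of the dienone C15=C5–C4(=O)–C3–C2=C1 builds.
Cuts, last to first: C11/C12 diol (epoxide, trans-diaxial opening); C14–Br (from C14–B with inversion, boron from conjugate borylation of a ring-A dienone); C7–C8 (para-alkylative dearomatisation of a C10 aryl group, closing ring B); C4 isopropyl (enol triflate coupling, exo hydrogenation); C5–C10 (semipinacol bridge enlargement, C5 moving from C1 to the new carbon C10); C2–C15 and C1–C5 (photocycloaddition).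
Forward: acyclic dienone 8 → bicyclo[2.1.1]hexane 9 (two rings, step 6) → cyclobutanone 13 → norbornanone 23 (step 14) → ring B by dearomatisation (step 23; ring A arrives as the arene) → ring-A tailoring (steps 24–28).
Stereochemistry: C2/C5 are set in the racemic photoadduct and the enantiomer is taken by resolution of ketone 12. C10, C1 and C4 follow from thermodynamic and exo-face control on the norbornane, and C8 from the norbornane-fixed chair of the closing ring B. C14, C9, C11 and C12 follow from attack anti to the angular C8 methyl, inversion at boron-bearing C14 and diaxial epoxide opening.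

Key step: step 6

Remark: the photocycloaddition is run on achiral 8 and gives a racemate; 9–12 are drawn as the enantiomer kept after step 10, and 5-methoxy-2-methylbenzaldehyde 14 is taken as a catalogue compound.

Step 1
Reactants: 1 3-methylideneoxolan-2-one (α-methylene-γ-butyrolactone)
Product: 2 3-methylideneoxolan-2-ol (racemic lactol)
Conditions: i-Bu2AlH (1.05 equiv), CH2Cl2, −78 °C; aq Rochelle salt
Reagents that add atoms: none
Why: Partial lactone reduction: the tetrahedral aluminium hemiacetal is stable at −78 °C, so hydride delivery should stop at the lactol, and 1,2-addition outruns conjugate reduction of the methylidene group.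

Step 2
Reactants: 2 3-methylideneoxolan-2-ol; 3 3-bromoprop-1-yne (propargyl bromide)
Product: 5 3-methylidenehept-6-yne-1,4-diol, via propa-1,2-dienylzinc bromide 4 (not isolated)
Conditions: Zn dust, THF/sat. aq NH4Cl, 0 °C → rt
Reagents that add atoms: none
Why: Barbier propargylation: the lactol equilibrates with 4-hydroxy-2-methylidenebutanal, whose aldehyde is captured 1,2 by the allenylzinc reagent through an SE2' transition state to give the homopropargylic alcohol (carbinol centre racemic, oxidised in step 5).

Step 3
Reactants: 5 3-methylidenehept-6-yne-1,4-diol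
Product: 6 1-(tert-butyldimethylsilyloxy)-3-methylidenehept-6-yn-4-ol
Conditions: TBSCl (1.05 equiv), imidazole, CH2Cl2, 0 °C
Reagents that add atoms: tert-butyldimethylsilyl chloride, CC(C)(C)[Si](C)(C)Cl
Why: Silyl ether formation, which discriminates the primary hydroxyl from the hindered secondary allylic one on steric grounds.

Step 4
Reactants: 6 1-(tert-butyldimethylsilyloxy)-3-methylidenehept-6-yn-4-ol
Product: 7 (E)-1-(tert-butyldimethylsilyloxy)-3-methylidene-7-(4,4,5,5-tetramethyl-1,3,2-dioxaborolan-2-yl)hept-6-en-4-ol
Conditions: B2pin2 (1.1 equiv), CuCl (5 mol %), Xantphos (5 mol %), NaOtBu (10 mol %), MeOH (2 equiv), THF, rt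
Reagents that add atoms: bis(pinacolato)diboron, CC1(C)OB(OC1(C)C)B1OC(C)(C)C(C)(C)O1
Why: Copper-catalysed protoboration (syn borylcupration, then protonation by methanol) puts boron on the alkyne terminus and gives the (E)-alkenylboronate, and it tolerates the free hydroxyl and the 1,1-disubstituted alkene because no enone is present yet.

Step 5
Reactants: 7 the (E)-alkenylboronate alcohol
Product: 8 (E)-1-(tert-butyldimethylsilyloxy)-3-methylidene-7-(4,4,5,5-tetramethyl-1,3,2-dioxaborolan-2-yl)hept-6-en-4-one
Conditions: Dess–Martin periodinane, CH2Cl2, 0 °C → rt; used at once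
Reagents that add atoms: none
Why: Dess–Martin oxidation of the secondary allylic alcohol under near-neutral conditions should give the α-methylene ketone without moving the β,γ-double bond into conjugation.

Step 6
Reactants: 8 the 1,5-dien-3-one (C15=C5–C4(=O)–C3–C2=C1–B)
Product: 9 1-[2-(tert-butyldimethylsilyloxy)ethyl]-5-(4,4,5,5-tetramethyl-1,3,2-dioxaborolan-2-yl)bicyclo[2.1.1]hexan-2-one (racemic; both epimers at the boron-bearing bridge C1)
Conditions: xanthone (20 mol %), hν (350 nm), degassed MeCN (0.01 M), 20 °C
Reagents that add atoms: none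
Why: Triplet energy transfer from xanthone excites the α-methylene ketone, whose β-carbon C15 adds to C2 of the alkenylboronate (rule of five) to give a 1,4-biradical (tertiary α-keto radical at C5, α-boryl radical at C1) that collapses by C1–C5 coupling after intersystem crossing. The closest known reaction type is the sensitised crossed intramolecular [2+2] photocycloaddition of hexa-1,5-dien-3-ones to bicyclo[2.1.1]hexan-2-ones, alkenylboronate partners included. The five-membered ring C15–C5–C4–C3–C2 closes by 5-exo-trig radical addition and the four-membered ring C5–C15–C2–C1 by biradical recombination. The bridgehead centres C2 and C5 are locked to each other by the bicyclic frame and form as a racemate (absolute configuration comes from step 10), while the C1 epimers are erased when C1 becomes a ketone in step 9. The step needs crossed rather than straight regiochemistry and no singlet 1,3-acyl shift or product photolysis; the two-atom tether makes 1,5-closure much faster than 1,6-closure, and exclusive sensitisation at 350 nm, where 8 and 9 barely absorb, should keep the other channels closed.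

Step 7
Reactants: 9 the borylated bicyclo[2.1.1]hexan-2-one
Product: 10 2-[1-[2-(tert-butyldimethylsilyloxy)ethyl]-2-methylidenebicyclo[2.1.1]hexan-5-yl]-4,4,5,5-tetramethyl-1,3,2-dioxaborolane (racemic, epimers at C1)
Conditions: Ph3PCH3Br, KOtBu, THF, 0 °C → rt
Reagents that add atoms: methyltriphenylphosphonium bromide, C[P+](c1ccccc1)(c1ccccc1)c1ccccc1.[Br-]
Why: Wittig methylenation removes the C4 carbonyl before C1 is oxygenated, so the C1 alkoxide made next cannot cleave the C1–C5 bond by retro-aldol (de Mayo-type) fragmentation, and it turns C5 into an allylic quaternary carbon for step 14.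

Step 8
Reactants: 10 the methylidene boronate
Product: 11 1-[2-(tert-butyldimethylsilyloxy)ethyl]-2-methylidenebicyclo[2.1.1]hexan-5-ol (racemic, epimers at C1)
Conditions: NaBO3·4H2O, THF/H2O (1:1), rt
Reagents that add atoms: sodium perborate tetrahydrate, [Na+].[O-]OB=O.O.O.O.O
Why: Perborate oxidation of the carbon–boron bond (1,2-shift from boron to oxygen with retention) is mild enough for the silyl ether, the alkene and the strained ring.

Step 9
Reactants: 11 the bicyclic cyclobutanol
Product: 12 1-[2-(tert-butyldimethylsilyloxy)ethyl]-2-methylidenebicyclo[2.1.1]hexan-5-one (racemic)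
Conditions: Dess–Martin periodinane, CH2Cl2, 0 °C → rt
Reagents that add atoms: none
Why: Dess–Martin oxidation should convert the strained cyclobutanol into the cyclobutanone without the ring cleavage that one-electron oxidants cause, and it merges both C1 epimers into one racemate.

Step 10
Reactants: 12 the racemic cyclobutanone
Product: 13 the same ketone as a single enantiomer (configuration at C2 and C5 as in the target)
Conditions: preparative SFC on amylose tris(3,5-dimethylphenylcarbamate), CO2/i-PrOH
Reagents that add atoms: none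
Why: Resolution by chromatography on a chiral stationary phase is the source of absolute configuration; 12 has only the two mutually locked bridgehead centres, and the wanted enantiomer can be assigned by anomalous-dispersion X-ray analysis of selenide 21.

Step 11
Reactants: 14 5-methoxy-2-methylbenzaldehyde
Product: 18 3-methoxy-2,6-dimethylbenzaldehyde, via lithium α-amino alkoxide 15 (not isolated), via ring-lithiated α-amino alkoxide 16 (not isolated), via C-methylated α-amino alkoxide 17 (not isolated)
Conditions: Me2NCH2CH2NHMe, n-BuLi, THF, −20 °C; n-BuLi, −20 °C; MeI, −78 °C → rt; aq HCl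
Reagents that add atoms: iodomethane, CI
Why: Directed ortho-metalation: the in situ α-amino alkoxide and the methoxy group together direct lithiation to the ring carbon between them, and methylation followed by hydrolytic release of the aldehyde gives the 2,6-dimethyl pattern.

Step 12
Reactants: 18 3-methoxy-2,6-dimethylbenzaldehyde
Product: 19 3-[bis(phenylselanyl)methyl]-1-methoxy-2,4-dimethylbenzene
Conditions: PhSeH (2.2 equiv), ZnCl2 (cat.), CH2Cl2, rt
Reagents that add atoms: benzeneselenol, [SeH]c1ccccc1
Why: Lewis acid-catalysed selenoacetalisation of the aldehyde gives the precursor for selenium–lithium exchange, which avoids deprotonating a twisted, poorly stabilised benzylic position.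

Step 13
Reactants: 19 the selenoacetal; 13 the enantiopure cyclobutanone
Product: 21 5-[(3-methoxy-2,6-dimethylphenyl)(phenylselanyl)methyl]-1-[2-(tert-butyldimethylsilyloxy)ethyl]-2-methylidenebicyclo[2.1.1]hexan-5-ol (diastereomer mixture at C1/C10), via α-selenobenzyllithium 20 (not isolated)
Conditions: 19, n-BuLi, THF, −78 °C; then 13, −78 → −40 °C; aq NH4Cl
Reagents that add atoms: none
Why: Selenium–lithium exchange gives an α-selenoalkyllithium that adds 1,2 to the non-enolisable, strain-activated cyclobutanone; the two new centres form as a mixture that converges in step 14.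

Step 14
Reactants: 21 the β-hydroxy selenide
Product: 23 norbornan-2-one (C1 ketone; exo 3-methoxy-2,6-dimethylphenyl at C10; methylidene at C4; CH2CH2OTBS at C5), via endo-aryl C10 epimer 22 (not isolated)
Conditions: AgBF4, 2,6-di-tert-butyl-4-methylpyridine, CH2Cl2, −20 °C → rt; then DBU (cat.), rt
Reagents that add atoms: none
Why: Semipinacol ring enlargement of a β-hydroxy selenide: silver-assisted loss of selenium from benzylic C10 drives a 1,2-shift of the allylic, quaternary and more electron-rich C5 (in preference to C2) from C1 to C10 with release of cyclobutane strain, and DBU then equilibrates C10 so that the bulky aryl group sits exo.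

Step 15
Reactants: 23 the norbornanone
Product: 24 the C1 endo alcohol (hydroxyl trans to the exo aryl group)
Conditions: Li, NH3(l)/THF, −78 °C; NH4Cl
Reagents that add atoms: none
Why: Dissolving-metal ketone reduction: protonation of the C1 ketyl/carbanion from the open exo face and the lower energy of the trans product (no eclipsing with the exo aryl group) should both place the hydroxyl endo.

Step 16
Reactants: 24 the endo alcohol
Product: 26 the C1 endo methyl ether, via sodium alkoxide 25 (not isolated)
Conditions: NaH, MeI, THF/DMF, 0 °C → rt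
Reagents that add atoms: iodomethane, CI
Why: Williamson etherification; no other acidic hydroxyl is present and the configuration at C1 is not touched.

Step 17
Reactants: 26 the methyl ether with C4 methylidene
Product: 28 the C4 ketone, via vicinal diol 27 (not isolated)
Conditions: OsO4 (cat.), NaIO4, 2,6-lutidine, dioxane/H2O, rt
Reagents that add atoms: osmium tetroxide, O=[Os](=O)(=O)=O; sodium periodate, [Na+].[O-]I(=O)(=O)=O
Why: Lemieux–Johnson oxidation (osmylation, then periodate cleavage) unmasks the C4 ketone without attacking the electron-rich arene.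

Step 18
Reactants: 28 the C4 ketone
Product: 30 the C3=C4 enol triflate, via potassium enolate 29 (not isolated)
Conditions: KN(SiMe3)2, THF, −78 °C; PhNTf2, −78 → 0 °C
Reagents that add atoms: N-phenylbis(trifluoromethanesulfonimide), O=S(=O)(N(c1ccccc1)S(=O)(=O)C(F)(F)F)C(F)(F)F
Why: Enol triflate formation is regiospecific because C3 is the only enolisable position (C5 is quaternary).

Step 19
Reactants: 30 the enol triflate
Product: 31 the C4 isopropenyl diene (C3=C4–C(CH3)=CH2)
Conditions: isopropenylboronic acid pinacol ester, PdCl2(dppf) (5 mol %), K3PO4, THF/H2O, 60 °C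
Reagents that add atoms: isopropenylboronic acid pinacol ester, CC(=C)B1OC(C)(C)C(C)(C)O1
Why: Suzuki–Miyaura coupling of an alkenyl triflate with an alkenylboronate brings in the three isopropyl carbons.

Step 20
Reactants: 31 the diene
Product: 32 the C4 endo-isopropyl norbornane (aryl methyl ether, silyl ether)
Conditions: H2 (3 atm), Pd/C, EtOAc, rt
Reagents that add atoms: none
Why: Heterogeneous hydrogenation of the norbornene-type diene should deliver hydrogen to C4 from the exo face (the C15 side; the endo face is screened by the C1 methoxy group), so the isopropyl group ends up endo.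

Step 21
Reactants: 32 the aryl methyl ether
Product: 33 the phenol
Conditions: NaSEt, DMF, 120 °C
Reagents that add atoms: none
Why: Nucleophilic (SN2) demethylation by thiolate cleaves only the aryl methyl ether because phenoxide is the better leaving group; the alkyl methyl ether at C1 is inert.

Step 22
Reactants: 33 the phenol silyl ether
Product: 34 the phenol with a 2-bromoethyl group on C5 (C7–Br)
Conditions: Ph3PBr2, CH2Cl2, 0 °C → rt
Reagents that add atoms: dibromotriphenylphosphorane, BrP(Br)(c1ccccc1)(c1ccccc1)c1ccccc1
Why: Appel-type bromination: Ph3PBr2 converts the primary silyl ether directly into the bromide through an oxyphosphonium ion, and the phenol is recovered unchanged on work-up.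

Step 23
Reactants: 34 the bromoethyl phenol
Product: 36 the tetracyclic cross-conjugated dienone (C12=O; C9=C11; C13=C14; C8 methyl cis to H-10), via potassium phenoxide 35 (not isolated)
Conditions: KOtBu (1.05 equiv), t-BuOH, 80 °C, high dilution
Reagents that add atoms: none
Why: Intramolecular para-alkylation of a phenoxide (alkylative dearomatisation): the tether reaches only the two methyl-bearing carbons next to C9, the para carbon C8 has the larger coefficient and is less crowded than C11 beside the solvated oxygen, and the norbornane-fixed chair of the forming ring B puts the C8 methyl cis to H-10.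

Step 24
Reactants: 36 the dienone
Product: 37 the C14 pinacol boronate (boron anti to the C8 methyl; C9=C11–C12=O enone kept)
Conditions: B2pin2, CuCl (3 mol %), DPEphos (3 mol %), NaOtBu (9 mol %), MeOH (2 equiv), THF, rt
Reagents that add atoms: bis(pinacolato)diboron, CC1(C)OB(OC1(C)C)B1OC(C)(C)C(C)(C)O1
Why: Copper-catalysed conjugate borylation takes the less substituted enone of the dienone; the boryl–copper adds to C14 anti to the pseudoaxial C8 methyl, and the tetrasubstituted C9=C11 enone is inert.

Step 25
Reactants: 37 the β-boryl enone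
Product: 39 the C11=C12 enol triflate with trans ring fusion (H-9 anti to the C8 methyl), via lithium enolate 38 (not isolated)
Conditions: Li, NH3(l)/THF, t-BuOH (1 equiv), −78 °C; NH3 removed; PhNTf2, THF, 0 °C → rt
Reagents that add atoms: N-phenylbis(trifluoromethanesulfonimide), O=S(=O)(N(c1ccccc1)S(=O)(=O)C(F)(F)F)C(F)(F)F
Why: Dissolving-metal enone reduction with regiospecific enolate trapping: β-protonation at C9 should give the trans-fused decalin, and the enolate formed only toward C11 is O-sulfonylated.

Step 26
Reactants: 39 the enol triflate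
Product: 40 the C11=C12 alkene with the axial C14 boronate
Conditions: Pd(OAc)2 (5 mol %), PPh3, n-Bu3N, HCO2H, DMF, 60 °C
Reagents that add atoms: none
Why: Palladium-catalysed formate reduction of an enol triflate (oxidative addition, formate exchange, decarboxylation, reductive elimination) fixes the alkene position and leaves the alkylboronate alone.

Step 27
Reactants: 40 the alkene boronate
Product: 42 the C14 equatorial bromide (Br cis to the C8 methyl), via lithium boronate complex 41 (not isolated)
Conditions: 3,5-(CF3)2C6H3Br, n-BuLi, THF, −78 °C; 40; then NBS, −78 °C → rt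
Reagents that add atoms: N-bromosuccinimide, O=C1CCC(=O)N1Br
Why: Stereoinvertive bromodeboronation: the aryl boronate complex reacts with NBS by backside electrophilic substitution (SE2 with inversion), turning the axial C14–B bond into the equatorial C14–Br bond, and the electron-poor aryl group keeps bromination away from the aryl–boron bond.

Step 28
Reactants: 42 the bromo alkene
Product: 44 CNP0130529.1 (target), via C11–C12 epoxide 43 (not isolated)
Conditions: mCPBA, CH2Cl2, 0 °C; then aq HClO4 (cat.), THF, rt
Reagents that add atoms: 3-chloroperbenzoic acid, OOC(=O)c1cccc(Cl)c1; water, O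
Why: Epoxidation, then acid-catalysed trans-diaxial (Fürst–Plattner) hydrolysis: the peracid attacks the alkene face anti to the axial C8 methyl and water opens the epoxide at tertiary C11 from the other face, giving axial hydroxyls at C11 and C12 and an equatorial C11 methyl.

Compound list
1 | 3-methylideneoxolan-2-one (α-methylene-γ-butyrolactone) | C=C1CCOC1=O | starting material
2 | 3-methylideneoxolan-2-ol (racemic lactol) | OC1OCCC1=C | intermediate
3 | 3-bromoprop-1-yne (propargyl bromide) | C#CCBr | starting material
4 | propa-1,2-dienylzinc bromide | C=C=C[Zn]Br | intermediate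
5 | 3-methylidenehept-6-yne-1,4-diol (racemic) | C#CCC(O)C(=C)CCO | intermediate
6 | 1-(tert-butyldimethylsilyloxy)-3-methylidenehept-6-yn-4-ol (racemic) | C#CCC(O)C(=C)CCO[Si](C)(C)C(C)(C)C | intermediate
7 | (E)-1-(tert-butyldimethylsilyloxy)-3-methylidene-7-(4,4,5,5-tetramethyl-1,3,2-dioxaborolan-2-yl)hept-6-en-4-ol (racemic) | OC(C/C=C/B1OC(C)(C)C(C)(C)O1)C(=C)CCO[Si](C)(C)C(C)(C)C | intermediate
8 | (E)-1-(tert-butyldimethylsilyloxy)-3-methylidene-7-(4,4,5,5-tetramethyl-1,3,2-dioxaborolan-2-yl)hept-6-en-4-one | C=C(CCO[Si](C)(C)C(C)(C)C)C(=O)C/C=C/B1OC(C)(C)C(C)(C)O1 | intermediate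
9 | 1-[2-(tert-butyldimethylsilyloxy)ethyl]-5-(pinacolboryl)bicyclo[2.1.1]hexan-2-one; racemic, carried enantiomer drawn, both epimers at the boron-bearing bridge | CC1(C)OB(OC1(C)C)C3[C@H]2CC(=O)[C@]3(CCO[Si](C)(C)C(C)(C)C)C2 | intermediate
10 | 2-methylidene analogue of 9 (racemic, both boron epimers) | CC1(C)OB(OC1(C)C)C3[C@H]2CC(=C)[C@]3(CCO[Si](C)(C)C(C)(C)C)C2 | intermediate
11 | 1-[2-(tert-butyldimethylsilyloxy)ethyl]-2-methylidenebicyclo[2.1.1]hexan-5-ol (racemic, both carbinol epimers) | OC3[C@H]2CC(=C)[C@]3(CCO[Si](C)(C)C(C)(C)C)C2 | intermediate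
12 | 1-[2-(tert-butyldimethylsilyloxy)ethyl]-2-methylidenebicyclo[2.1.1]hexan-5-one (racemic) | O=C1[C@H]2CC(=C)[C@]1(CCO[Si](C)(C)C(C)(C)C)C2 | intermediate
13 | the same ketone, single enantiomer (bridgeheads as C2 and C5 of the target) | O=C1[C@H]2CC(=C)[C@]1(CCO[Si](C)(C)C(C)(C)C)C2 | intermediate
14 | 5-methoxy-2-methylbenzaldehyde | COc1ccc(C)c(C=O)c1 | starting material
15 | lithium α-[methyl(2-dimethylaminoethyl)amino]-5-methoxy-2-methylbenzyl alkoxide | COc1ccc(C)c(C([O-])N(C)CCN(C)C)c1.[Li+] | intermediate
16 | its 6-lithio derivative (lithium between the alkoxide-bearing carbon and the methoxy group) | COc1ccc(C)c(C([O-])N(C)CCN(C)C)c1[Li].[Li+] | intermediate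
17 | the 6-methylated α-amino alkoxide | COc1ccc(C)c(C([O-])N(C)CCN(C)C)c1C.[Li+] | intermediate
18 | 3-methoxy-2,6-dimethylbenzaldehyde | COc1ccc(C)c(C=O)c1C | intermediate
19 | 3-[bis(phenylselanyl)methyl]-1-methoxy-2,4-dimethylbenzene | COc1ccc(C)c(C([Se]c2ccccc2)[Se]c2ccccc2)c1C | intermediate
20 | [(3-methoxy-2,6-dimethylphenyl)(phenylselanyl)methyl]lithium | COc1ccc(C)c(C([Li])[Se]c2ccccc2)c1C | intermediate
21 | β-hydroxy selenide: tertiary C1 carbinol of the bicyclo[2.1.1]hexane bearing CH(Ar)(SePh) (Ar = 3-methoxy-2,6-dimethylphenyl), mixture at C1 and C10 | OC1(C([Se]c3ccccc3)c3c(C)ccc(OC)c3C)[C@H]2CC(=C)[C@]1(CCO[Si](C)(C)C(C)(C)C)C2 | intermediate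
22 | norbornan-2-one with endo aryl at C10 (C10 epimer of 23) | O=C1[C@H]2CC(=C)[C@]([C@H]1c3c(C)ccc(OC)c3C)(CCO[Si](C)(C)C(C)(C)C)C2 | intermediate
23 | norbornan-2-one: C1 ketone, exo 3-methoxy-2,6-dimethylphenyl at C10, methylidene at C4, CH2CH2OTBS at bridgehead C5 | O=C1[C@H]2CC(=C)[C@]([C@@H]1c3c(C)ccc(OC)c3C)(CCO[Si](C)(C)C(C)(C)C)C2 | intermediate
24 | C1 endo alcohol of 23 (OH trans to the exo aryl group) | O[C@H]1[C@H]2CC(=C)[C@]([C@@H]1c3c(C)ccc(OC)c3C)(CCO[Si](C)(C)C(C)(C)C)C2 | intermediate
25 | sodium alkoxide of 24 | [Na+].[O-][C@H]1[C@H]2CC(=C)[C@]([C@@H]1c3c(C)ccc(OC)c3C)(CCO[Si](C)(C)C(C)(C)C)C2 | intermediate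
26 | C1 endo methyl ether | CO[C@H]1[C@H]2CC(=C)[C@]([C@@H]1c3c(C)ccc(OC)c3C)(CCO[Si](C)(C)C(C)(C)C)C2 | intermediate
27 | C4 hydroxy, C4 hydroxymethyl diol from 26 (C4 epimers) | CO[C@H]1[C@H]2CC(O)(CO)[C@]([C@@H]1c3c(C)ccc(OC)c3C)(CCO[Si](C)(C)C(C)(C)C)C2 | intermediate
28 | C4 ketone (C1 endo OMe, C10 exo aryl) | CO[C@H]1[C@H]2CC(=O)[C@]([C@@H]1c3c(C)ccc(OC)c3C)(CCO[Si](C)(C)C(C)(C)C)C2 | intermediate
29 | potassium C3=C4 enolate of 28 | CO[C@H]1[C@H]2C=C([O-])[C@]([C@@H]1c3c(C)ccc(OC)c3C)(CCO[Si](C)(C)C(C)(C)C)C2.[K+] | intermediate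
30 | C3=C4 enol triflate | CO[C@H]1[C@H]2C=C(OS(=O)(=O)C(F)(F)F)[C@]([C@@H]1c3c(C)ccc(OC)c3C)(CCO[Si](C)(C)C(C)(C)C)C2 | intermediate
31 | C4 isopropenyl norbornene (diene) | CO[C@H]1[C@H]2C=C(C(C)=C)[C@]([C@@H]1c3c(C)ccc(OC)c3C)(CCO[Si](C)(C)C(C)(C)C)C2 | intermediate
32 | C4 endo-isopropyl norbornane, aryl methyl ether | CO[C@H]1[C@H]2C[C@@H](C(C)C)[C@]([C@@H]1c3c(C)ccc(OC)c3C)(CCO[Si](C)(C)C(C)(C)C)C2 | intermediate
33 | the corresponding phenol (3-hydroxy-2,6-dimethylphenyl at C10) | CO[C@H]1[C@H]2C[C@@H](C(C)C)[C@]([C@@H]1c3c(C)ccc(O)c3C)(CCO[Si](C)(C)C(C)(C)C)C2 | intermediate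
34 | phenol with 2-bromoethyl on C5 | CO[C@H]1[C@H]2C[C@@H](C(C)C)[C@]([C@@H]1c3c(C)ccc(O)c3C)(CCBr)C2 | intermediate
35 | potassium phenoxide of 34 | CO[C@H]1[C@H]2C[C@@H](C(C)C)[C@]([C@@H]1c3c(C)ccc([O-])c3C)(CCBr)C2.[K+] | intermediate
36 | tetracyclic dienone: ring A cyclohexa-2,5-dienone (C12=O, C9=C11 with C11 methyl, C13=C14), quaternary C8 methyl cis to H-10 | CO[C@H]1[C@H]2C[C@@H](C(C)C)[C@]3(CC[C@@]4(C)C([C@H]13)=C(C)C(=O)C=C4)C2 | intermediate
37 | C14 pinacol boronate of the C9=C11 enone, boron anti to the C8 methyl | CO[C@H]1[C@H]2C[C@@H](C(C)C)[C@]3(CC[C@@]4(C)C([C@H]13)=C(C)C(=O)C[C@H]4B5OC(C)(C)C(C)(C)O5)C2 | intermediate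
38 | lithium C11=C12 enolate, trans-fused (H-9 anti to the C8 methyl) | CO[C@H]1[C@H]2C[C@@H](C(C)C)[C@]3(CC[C@@]4(C)[C@H]([C@H]13)C(C)=C([O-])C[C@H]4B5OC(C)(C)C(C)(C)O5)C2.[Li+] | intermediate
39 | C11=C12 enol triflate (C12–OTf), axial C14 boronate | CO[C@H]1[C@H]2C[C@@H](C(C)C)[C@]3(CC[C@@]4(C)[C@H]([C@H]13)C(C)=C(OS(=O)(=O)C(F)(F)F)C[C@H]4B5OC(C)(C)C(C)(C)O5)C2 | intermediate
40 | C11=C12 alkene, axial C14 boronate | CO[C@H]1[C@H]2C[C@@H](C(C)C)[C@]3(CC[C@@]4(C)[C@H]([C@H]13)C(C)=CC[C@H]4B5OC(C)(C)C(C)(C)O5)C2 | intermediate
41 | lithium [3,5-bis(trifluoromethyl)phenyl]boronate complex of 40 | CO[C@H]1[C@H]2C[C@@H](C(C)C)[C@]3(CC[C@@]4(C)[C@H]([C@H]13)C(C)=CC[C@H]4[B-]5(c6cc(C(F)(F)F)cc(C(F)(F)F)c6)OC(C)(C)C(C)(C)O5)C2.[Li+] | intermediate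
42 | C11=C12 alkene with equatorial C14 bromide (cis to the C8 methyl) | CO[C@H]1[C@H]2C[C@@H](C(C)C)[C@]3(CC[C@@]4(C)[C@H]([C@H]13)C(C)=CC[C@@H]4Br)C2 | intermediate
43 | C11–C12 epoxide on the face anti to the C8 methyl | CO[C@H]1[C@H]2C[C@@H](C(C)C)[C@]3(CC[C@@]4(C)[C@H]([C@H]13)[C@@]5(C)O[C@H]5C[C@@H]4Br)C2 | intermediate
44 | CNP0130529.1 | CO[C@H]1[C@H]2C[C@@H](C(C)C)[C@]3(CC[C@@]4(C)[C@H]([C@H]13)[C@](C)(O)[C@@H](O)C[C@@H]4Br)C2 | target

Total steps: 28. Longest linear sequence: 26 (steps 1–10 and 13–28); steps 11–12 prepare the aryl fragment.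

Steps most likely to fail

Step 27. Backside electrophilic attack at C14, which lies next to the quaternary C8, may be slow enough for homolytic or front-side pathways to take over, so the bromide could form with eroded or reversed configuration. The fallback sets out from 40. Perborate oxidation (retention) gives the axial C14 alcohol F1, and Dess–Martin oxidation gives the β,γ-unsaturated C14 ketone F2. Condensation with hydrazine gives the hydrazone F3, and oxidation with CuBr2/Et3N gives the geminal dibromide F4. Mono-reduction with Bu3SnH (Et3B/O2, −78 °C), in which the α-bromo radical takes hydrogen on the face anti to the axial C8 methyl, comes back to the route at 42.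

Step 23. The ambident phenoxide may lose regiocontrol, with C7 bonding to the ortho carbon C11 in place of the para carbon C8. The fallback sets out from 34 and uses that mode on purpose: a lithium phenoxide in toluene (LiOtBu), where the metal holds the oxygen near the electrophile, favours ortho closure to the linear 2,4-cyclohexadienone F5. Because the two aryl methyl groups are interchangeable, F5 has the correct carbon skeleton, with its carbonyl at C14 next to C8. Dissolving-metal 1,6-reduction (Li, NH3) with kinetic α-protonation gives the ketone F2 of the first fallback, and the same hydrazone, dibromide and tin hydride sequence comes back at 42, bypassing steps 24–27.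

Step 25. Amide or alkoxide may attack the boronate, and an enolate chelated to the neighbouring boron may be triflated sluggishly, leading to protodeboronation or the simple saturated ketone. The fallback sets out from 37. Hydrogen-atom-transfer conjugate reduction (Mn(dpm)3, PhSiH3, i-PrOH) gives the trans-fused saturated ketone F6, with hydrogen entering C9 anti to the C8 methyl. Thermodynamic enol triflate formation on the more substituted side (Tf2O, 2,6-di-tert-butyl-4-methylpyridine) comes back at 39.

Further compounds
F1 | step 27 | axial C14 alcohol of the C11=C12 alkene | CO[C@H]1[C@H]2C[C@@H](C(C)C)[C@]3(CC[C@@]4(C)[C@H]([C@H]13)C(C)=CC[C@H]4O)C2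
F2 | step 27 | C14 ketone with C11=C12 alkene, trans-fused | CO[C@H]1[C@H]2C[C@@H](C(C)C)[C@]3(CC[C@@]4(C)[C@H]([C@H]13)C(C)=CCC4=O)C2
F3 | step 27 | hydrazone of F2 | CO[C@H]1[C@H]2C[C@@H](C(C)C)[C@]3(CC[C@@]4(C)[C@H]([C@H]13)C(C)=CCC4=NN)C2
F4 | step 27 | C14 geminal dibromide | CO[C@H]1[C@H]2C[C@@H](C(C)C)[C@]3(CC[C@@]4(C)[C@H]([C@H]13)C(C)=CCC4(Br)Br)C2
F5 | step 23 | linear 2,4-cyclohexadienone from ortho closure (C14=O, C12=C13, C9=C11) | CO[C@H]1[C@H]2C[C@@H](C(C)C)[C@]3(CC[C@@]4(C)C([C@H]13)=C(C)C=CC4=O)C2
F6 | step 25 | trans-fused saturated C12 ketone with C14 boronate | CO[C@H]1[C@H]2C[C@@H](C(C)C)[C@]3(CC[C@@]4(C)[C@H]([C@H]13)C(C)C(=O)C[C@H]4B5OC(C)(C)C(C)(C)O5)C2
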